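Ring C of the flavan is the hinge: C4 carries flavanone carbon C8'' and is bonded to ring-A carbon C4a, which lies ortho to the ring oxygen O1, while C2 sits two bonds from C4. Cutting C4–C4a and O1–C2 leads to 3,5-dimethoxyphenol and an (E)-enal mounted on C8'' of dibenzylated (S)-pinocembrin. Under a chiral secondary amine the phenol ortho carbon adds to the enal β-carbon and the phenol oxygen traps the freed aldehyde as a lactol, so one operation makes both bonds, closes ring C and sets C4. Aryl transfer to the lactol, Mitsunobu closure with inversion and hydrogenolysis complete the target.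

Key step: step 4

Remark: flavan atoms are numbered O1–C8a and flavanone atoms carry double primes; the descriptor R at flavan C4 rests on ranking C8'' above C4a, the C4 and C2 aryl groups are trans, and where a name and a SMILES string could be read differently the SMILES string holds.

Step 1
Reactants: 1 (S)-pinocembrin, (2S)-5,7-dihydroxy-2-phenylchroman-4-one
Product: 2 (2S)-5,7-bis(benzyloxy)-2-phenylchroman-4-one
Conditions: NaH (2.05 equiv), DMF, 0 °C; BnBr (2.4 equiv), nBu4NI (5 mol %), 0 °C → rt; AcOH quench
Reagents that add atoms: benzyl bromide, BrCc1ccccc1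
Why: Williamson etherification of the two sodium phenoxides, formed irreversibly with only two equivalents of hydride so that no base remains to deprotonate C3'' once the chelated 5''-oxygen is alkylated, which should prevent retro-oxa-Michael opening of the pyranone and so keep C2'' in its S configuration.

Step 2
Reactants: 2 (2S)-5,7-bis(benzyloxy)-2-phenylchroman-4-one
Product: 3 (2S)-5,7-bis(benzyloxy)-8-iodo-2-phenylchroman-4-one
Conditions: NIS (1.05 equiv), TFA (20 mol %), MeCN, 0 °C → rt, dark
Reagents that add atoms: N-iodosuccinimide, O=C1CCC(=O)N1I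
Why: Electrophilic aromatic iodination in which C8'', flanked by one benzyloxy group and the ring oxygen, is less shielded than C6'' between two benzyloxy groups, the regiochemistry typical of 5,7-dialkoxyflavonoids with iodonium sources, while the mild acid leaves C2'' untouched.

Step 3
Reactants: 3 (2S)-5,7-bis(benzyloxy)-8-iodo-2-phenylchroman-4-one; 4 (E)-2-(3,3-diethoxyprop-1-en-1-yl)-4,4,5,5-tetramethyl-1,3,2-dioxaborolane
Product: 6 (2E)-3-[(2S)-5,7-bis(benzyloxy)-4-oxo-2-phenylchroman-8-yl]prop-2-enal, via diethyl acetal 5 (not isolated)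
Conditions: Pd(dppf)Cl2 (5 mol %), NaHCO3 (3 equiv), degassed DME/H2O, 70 °C; then 1 M HCl, THF, rt
Reagents that add atoms: water, O
Why: Suzuki–Miyaura coupling of the aryl iodide with the alkenylboronate proceeds with retention of the E geometry under hydrogencarbonate, a base too weak to open the flavanone, and dilute acid then hydrolyses the allylic acetal 5 to the enal.

Step 4
Reactants: 6 (2E)-3-[(2S)-5,7-bis(benzyloxy)-4-oxo-2-phenylchroman-8-yl]prop-2-enal; 7 3,5-dimethoxyphenol
Product: 9 (2S)-5,7-bis(benzyloxy)-8-[(4R)-2-hydroxy-5,7-dimethoxychroman-4-yl]-2-phenylchroman-4-one as both C2 lactol epimers, via hydroxy aldehyde 8 (not isolated)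
Conditions: (S)-2-[diphenyl(trimethylsilyloxy)methyl]pyrrolidine (20 mol %), PhCO2H (20 mol %), 7 (1.5 equiv), toluene, 0 °C → rt
Reagents that add atoms: none
Why: The amine condenses with the aldehyde of 6 to an E,s-trans iminium ion whose Re face at Cβ is covered by the diphenyl(silyloxy)methyl group, so the ortho carbon of 7 adds to the Si face and forms C4–C4a with the R configuration, after which rearomatisation and hydrolysis of the enamine release hydroxy aldehyde 8 and the catalyst. The closest known reaction type is the diarylprolinol silyl ether-catalysed Friedel–Crafts alkylation and hemiacetalisation of electron-rich phenols and naphthols with β-aryl enals, which gives 4-arylchroman-2-ols. Ring C then closes by 6-exo-trig addition of the phenolic oxygen to the aldehyde carbon (O1–C2), and the lactol epimers at C2 are of no consequence because C2 is reset in steps 5 and 6. C4 is the only new stereocentre that matters and is controlled by the catalyst alone, the resident C2'' centre being too remote to interfere, and the single E geometry of the enal from step 3 is the substrate feature that keeps this control clean. The step needs ortho and not para attack of the phenol, which the hydrogen bond from the phenolic OH to the benzoate-paired iminium ion and the crowding of the position between the two methoxy groups should secure, and it needs the aldehyde to react in preference to the ketone, which the peri-shielded, vinylogous-ester-like C4'' carbonyl ensures. An excess of 7 keeps the electron-rich ring A of 9 from adding to a second iminium ion.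

Step 5
Reactants: 9 (2S)-5,7-bis(benzyloxy)-8-[(4R)-2-hydroxy-5,7-dimethoxychroman-4-yl]-2-phenylchroman-4-one; 10 4-(benzyloxy)phenylboronic acid
Product: 13 (2S)-5,7-bis(benzyloxy)-8-[(1R,3R)-3-[4-(benzyloxy)phenyl]-3-hydroxy-1-(2-hydroxy-4,6-dimethoxyphenyl)propyl]-2-phenylchroman-4-one, via arylethylzinc 11 (not isolated), via ethylzinc phenoxide 12 (not isolated)
Conditions: 10 (3 equiv), Et2Zn (9 equiv), toluene, 60 °C; (−)-MIB [(2S)-3-exo-morpholinoisoborneol] (20 mol %), 0 °C; then 9 premixed with Et2Zn (1.05 equiv), toluene, 0 °C → rt; aq NH4Cl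
Reagents that add atoms: none
Why: Amino-alcohol-catalysed enantioselective aryl transfer from zinc to an aldehyde, in which boron-to-zinc exchange gives arylethylzinc 11, the extra equivalent of Et2Zn deprotonates lactol 9 so that it opens to ethylzinc phenoxide 12 with its aldehyde set free, and the zinc chelate of (−)-MIB, which directs zinc-bound groups to the Si face of aldehydes, should then deliver the aryl group of 11 to give the (R)-carbinol, while the ketone and the benzyl ethers are inert to organozinc reagents.

Step 6
Reactants: 13 (2S)-5,7-bis(benzyloxy)-8-[(1R,3R)-3-[4-(benzyloxy)phenyl]-3-hydroxy-1-(2-hydroxy-4,6-dimethoxyphenyl)propyl]-2-phenylchroman-4-one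
Product: 14 (2S)-5,7-bis(benzyloxy)-8-[(2S,4R)-2-[4-(benzyloxy)phenyl]-5,7-dimethoxychroman-4-yl]-2-phenylchroman-4-one
Conditions: PPh3 (1.5 equiv), DIAD (1.5 equiv), THF, 0 °C → rt
Reagents that add atoms: none
Why: Intramolecular Mitsunobu etherification in which the phenol displaces the activated benzylic oxygen by 6-exo-tet SN2 attack with inversion, converting the (R)-carbinol into the (2S) centre with the aryl group trans to the C4 substituent; any ionised fraction is expected to close to the same trans isomer because the C4 substituent is held axial by the C5 methoxy group and the C2 aryl group then prefers the equatorial position.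

Step 7
Reactants: 14 (2S)-5,7-bis(benzyloxy)-8-[(2S,4R)-2-[4-(benzyloxy)phenyl]-5,7-dimethoxychroman-4-yl]-2-phenylchroman-4-one
Product: 15 (2S)-5,7-dihydroxy-8-[(2S,4R)-2-(4-hydroxyphenyl)-5,7-dimethoxychroman-4-yl]-2-phenylchroman-4-one (CNP0188217.1)
Conditions: H2 (1 atm), Pd/C (10 wt %), EtOAc/MeOH, rt
Reagents that add atoms: none
Why: Hydrogenolysis of the three aryl benzyl ethers under neutral conditions, stopped after uptake of three equivalents of hydrogen so that the slower-reacting cyclic benzylic C–O bonds at C2 and C2'' and all three stereocentres stay intact.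

Compound list
1 | (S)-pinocembrin, (2S)-5,7-dihydroxy-2-phenylchroman-4-one | Oc1cc(O)c2c(c1)O[C@H](c1ccccc1)CC2=O | starting material
2 | (2S)-5,7-bis(benzyloxy)-2-phenylchroman-4-one | C(c1ccccc1)Oc1cc(OCc2ccccc2)c2c(c1)O[C@H](c1ccccc1)CC2=O | intermediate
3 | (2S)-5,7-bis(benzyloxy)-8-iodo-2-phenylchroman-4-one | Ic1c(OCc2ccccc2)cc(OCc2ccccc2)c2c1O[C@H](c1ccccc1)CC2=O | intermediate
4 | (E)-2-(3,3-diethoxyprop-1-en-1-yl)-4,4,5,5-tetramethyl-1,3,2-dioxaborolane | CCOC(OCC)/C=C/B1OC(C)(C)C(C)(C)O1 | starting material
5 | (2S)-5,7-bis(benzyloxy)-8-[(1E)-3,3-diethoxyprop-1-en-1-yl]-2-phenylchroman-4-one | CCOC(OCC)/C=C/c1c(OCc2ccccc2)cc(OCc2ccccc2)c2c1O[C@H](c1ccccc1)CC2=O | intermediate (not isolated)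
6 | (2E)-3-[(2S)-5,7-bis(benzyloxy)-4-oxo-2-phenylchroman-8-yl]prop-2-enal | O=C/C=C/c1c(OCc2ccccc2)cc(OCc2ccccc2)c2c1O[C@H](c1ccccc1)CC2=O | intermediate
7 | 3,5-dimethoxyphenol | COc1cc(O)cc(OC)c1 | starting material
8 | (3R)-3-[(2S)-5,7-bis(benzyloxy)-4-oxo-2-phenylchroman-8-yl]-3-(2-hydroxy-4,6-dimethoxyphenyl)propanal | COc1cc(OC)c(c(O)c1)[C@@H](CC=O)c1c(OCc2ccccc2)cc(OCc2ccccc2)c2c1O[C@H](c1ccccc1)CC2=O | intermediate (not isolated)
9 | (2S)-5,7-bis(benzyloxy)-8-[(4R)-2-hydroxy-5,7-dimethoxychroman-4-yl]-2-phenylchroman-4-one, both C2 lactol epimers | COc1cc(OC)c2c(c1)OC(O)C[C@H]2c1c(OCc2ccccc2)cc(OCc2ccccc2)c2c1O[C@H](c1ccccc1)CC2=O | intermediate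
10 | 4-(benzyloxy)phenylboronic acid | OB(O)c1ccc(OCc2ccccc2)cc1 | starting material
11 | [4-(benzyloxy)phenyl](ethyl)zinc | CC[Zn]c1ccc(OCc2ccccc2)cc1 | intermediate (not isolated)
12 | ethylzinc phenoxide of hydroxy aldehyde 8, the ring-opened form of deprotonated lactol 9, with both stereocentres arranged as in 8 | COc1cc(OC)c(c(O[Zn]CC)c1)[C@@H](CC=O)c1c(OCc2ccccc2)cc(OCc2ccccc2)c2c1O[C@H](c1ccccc1)CC2=O | intermediate (not isolated)
13 | (2S)-5,7-bis(benzyloxy)-8-[(1R,3R)-3-[4-(benzyloxy)phenyl]-3-hydroxy-1-(2-hydroxy-4,6-dimethoxyphenyl)propyl]-2-phenylchroman-4-one | COc1cc(OC)c(c(O)c1)[C@@H](C[C@@H](O)c1ccc(OCc2ccccc2)cc1)c1c(OCc2ccccc2)cc(OCc2ccccc2)c2c1O[C@H](c1ccccc1)CC2=O | intermediate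
14 | (2S)-5,7-bis(benzyloxy)-8-[(2S,4R)-2-[4-(benzyloxy)phenyl]-5,7-dimethoxychroman-4-yl]-2-phenylchroman-4-one | COc1cc(OC)c2c(c1)O[C@H](c1ccc(OCc3ccccc3)cc1)C[C@H]2c1c(OCc2ccccc2)cc(OCc2ccccc2)c2c1O[C@H](c1ccccc1)CC2=O | intermediate
15 | (2S)-5,7-dihydroxy-8-[(2S,4R)-2-(4-hydroxyphenyl)-5,7-dimethoxychroman-4-yl]-2-phenylchroman-4-one (CNP0188217.1) | COc1cc(OC)c2c(c1)O[C@H](c1ccc(O)cc1)C[C@H]2c1c(O)cc(O)c2c1O[C@H](c1ccccc1)CC2=O | target

Total step count: 7. Longest linear sequence: 7 steps (1 → 15).

Steps most likely to fail

1. Step 4 (key step). The β-carbon bears a doubly ortho-substituted, electron-rich aryl ring, so conjugate addition under the bulky catalyst may be slow. An unselective acid-catalysed pathway or reversal of the C–C bond formation could then erode conversion and facial selectivity at C4. The fallback sets out from 6 and 7 and returns at 9. Catalyst control is given up: 6 and 7 are condensed with an unhindered achiral ammonium salt (morpholinium trifluoroacetate, 30 mol %, CH2Cl2, rt to 40 °C). This is the long-known secondary-amine route from phenols and cinnamaldehydes to 4-arylchroman-2-ols. It should give (2S)-5,7-bis(benzyloxy)-8-(2-hydroxy-5,7-dimethoxychroman-4-yl)-2-phenylchroman-4-one as both C4 epimers F1. Because C2'' is fixed, these epimers are diastereomers, and the (4R) pair of lactol epimers is separated by preparative chromatography to give 9.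

2. Step 5. Aryl transfer through an unligated, phenoxide-assisted zinc pathway, or slow opening of the zinc lactolate, may give poor facial selectivity at the carbinol carbon. The fallback sets out from 9 and returns at 14. Lactol 9 is treated with 11 without a chiral ligand to give (2S)-5,7-bis(benzyloxy)-8-[(1R)-3-[4-(benzyloxy)phenyl]-3-hydroxy-1-(2-hydroxy-4,6-dimethoxyphenyl)propyl]-2-phenylchroman-4-one as both carbinol epimers F2. Ring C is then closed by acid-catalysed cyclodehydration (p-TsOH·H2O, 10 mol %, CH2Cl2, 0 °C), the classical flavan synthesis from 1-aryl-3-(2-hydroxyaryl)propan-1-ols. Both epimers converge on the same 4-benzyloxybenzylic cation, and closure under substrate control is expected to favour the 2,4-trans isomer 14 for the conformational reason given under step 6.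

3. Step 1. Slow alkylation of the chelated 5''-phenoxide leaves time for base-induced retro-oxa-Michael opening, which would erode the configuration at C2'' or divert material to the chalcone. The fallback sets out from 1 and returns at 2, and avoids base altogether. Mitsunobu etherification of the free 7''-OH with benzyl alcohol (PPh3, DIAD, THF), to which the chelated 5''-OH does not respond, gives (2S)-7-(benzyloxy)-5-hydroxy-2-phenylchroman-4-one F3. Silver-assisted benzylation (BnBr, Ag2O, DMF, rt, dark) then caps the chelated phenol to give 2.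

Further compounds
F1 | step 4 | (2S)-5,7-bis(benzyloxy)-8-(2-hydroxy-5,7-dimethoxychroman-4-yl)-2-phenylchroman-4-one, both C4 epimers | COc1cc(OC)c2c(c1)OC(O)CC2c1c(OCc2ccccc2)cc(OCc2ccccc2)c2c1O[C@H](c1ccccc1)CC2=O
F2 | step 5 | (2S)-5,7-bis(benzyloxy)-8-[(1R)-3-[4-(benzyloxy)phenyl]-3-hydroxy-1-(2-hydroxy-4,6-dimethoxyphenyl)propyl]-2-phenylchroman-4-one, both carbinol epimers | COc1cc(OC)c(c(O)c1)[C@@H](CC(O)c1ccc(OCc2ccccc2)cc1)c1c(OCc2ccccc2)cc(OCc2ccccc2)c2c1O[C@H](c1ccccc1)CC2=O
F3 | step 1 | (2S)-7-(benzyloxy)-5-hydroxy-2-phenylchroman-4-one | C(c1ccccc1)Oc1cc(O)c2c(c1)O[C@H](c1ccccc1)CC2=O
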